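(All runs stem from a simulated flask with made-up constants; scatter was added.)

One percentage of solid lost per hour cannot describe both earlier runs: by 8.00 h, delta has lost 14.9 % of its charge and zeta 9.60 %, a gap of 5.3 percentage points against a scatter of 1 point.

| setting | delta | zeta | flask |
|---|---|---|---|
| solid substrate | 28 mM | 44 mM | 20 mM |
| reagent | 40 mM | 40 mM | 40.0 mM |
| remark | run made earlier | run made earlier |  |
| time |  |  | 10 h |

- delta (time / h: solid substrate / %, first product / %, bis adduct / %): 0.417: 97.4, 0.8, 0; 1.33: 98.2, 0, 1.4; 2.50: 96.2, 2.8, 1.6; 3.00: 94.0, 1.7, 4.2; 5.00: 88.7, 3.5, 6.1; 6.00: 89.1, 3.8, 5.4; 8.00: 85.1, 4.6, 8.1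
- zeta (time / h: solid substrate / %, first product / %, bis adduct / %): 0.667: 98.3, 0.3, 2.0; 1.00: 100.0, 0, 0; 1.33: 96.7, 0, 0.4; 2.50: 96.3, 2.2, 2.2; 3.00: 95.2, 2.9, 2.7; 5.00: 93.6, 2.8, 2.6; 8.00: 90.4, 4.6, 7.2

(each reading ± 1 percentage point)

- as a solid, counted per litre of solution: solid substrate
- at the start none of the solid substrate is in solution

- the solid substrate standing at 10 h, as a percentage of the solid substrate charged (only what is still solid)
- the first product standing at 10 h, as a percentage of the solid substrate charged
- the bis adduct standing at 10 h, as a percentage of the solid substrate charged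

Counted per litre, the two losses meet. Delta gives 0.522 mM/h, this wear rate being the solid lost per litre and hour, and zeta gives 0.528 mM/h, though its charge is 1.57 times delta's.

In the new flask, c(solid substrate) is the smaller charge, so the substrate is the limiting reagent. Reckoned here, the wear rate takes 26.1 % of that charge by 10 h, leaving 73.9 %.

Two chemists accept this loss and dispute where it goes. The second sees 2.00 equivalents of reagent in the new flask, against 1.43 in delta, and sends the whole loss on to bis adduct, 26.1 %. The first answers that c(reagent) is 40.0 mM in all three flasks, and that first product read 36.2 % of the products in delta and 39.0 % in zeta at 8.00 h, despite their different equivalents.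

The first chemist's forecast, holding that the rate “does not depend on the solid load”, is 75 % solid, 9 % first product and 15 % bis adduct.

The flask gives 71.6 % solid, 9.34 % first product and 16.8 % bis adduct, so the forecast held.

    reagent + first product ⇌ bis adduct (K = 62.0 /M, k = 0.0210 /M/s)
    solid substrate ⇌ starting material, rate k2*(cs2 - [starting material]) while solid is left; crystals form when [starting material] > cs2 (solubility = 7.70 mM, k = 2.10 × 10⁻⁵ /s)
    starting material + reagent → first product (k = 0.0220 /M/s)
    starting material ⇌ dormant form (K = 2.00, k = 5.00 × 10⁻⁵ /s)

Starting material at 1.09 % and dormant form at 1.14 % hold hardly any of this flask's charge at 10.0 h. The wear rate gave 26.1 % lost, and this flask lost 28.4 %. The second chemist's region is the neighbour flask with 160 mM of reagent: against the same 26.1 %, that neighbour lost 28.9 %, and it holds 2.98 % first product and 25.4 % bis adduct.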